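**Strategy.** Ring B is disconnected across C1'–C2' and C5'–C6'. Its pattern, O4' para to C1' with the side chain on the neighbouring C3', is that of a 2-siloxy-3-alkylbutadiene added to a terminal alkyne held on chromone C2, a vinylogous acyl carbon. One Diels–Alder step therefore closes ring B, joins it to the finished chromone (rings A and C) and places all three ring B substituents; the 1,4-cyclohexadiene formed needs only dehydrogenation. The precursors are an (R)-configured bis-silyl diene, whose carbinol centre comes from a Sharpless kinetic resolution, and a 2-ethynyl-5-hydroxy-7-silyloxychromone. All protecting groups are silyl, so fluoride alone ends the synthesis.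

Key step: step 11

Remark: the chromone hydroxyls are carried free through steps 6 to 9 and only silyl groups are used afterwards, so that no strong acid meets the ortho-(2-hydroxy-3-methylbut-3-enyl)phenol, which could cyclise; commercial phloroacetophenone hydrate is assumed to be dried before step 6.

**Diene fragment**

Step 1
Reactants: 1 methacrolein; 2 2,3-dibromopropene
Product: 4 rac-5-bromo-2-methylhexa-1,5-dien-3-ol, via diallyltin dibromide 3 (not isolated)
Conditions: Sn powder, HBr (cat.), Et2O/H2O, rt
Reagents that add atoms: none
Why: Tin-mediated Barbier allylation, in which tin inserts only into the allylic C–Br bond and the resulting allyltin adds 1,2 to the enal through a cyclic allyl-transfer transition state, should give the racemic 2-bromohomoallylic alcohol with the vinyl bromide intact.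

Step 2
Reactants: 4 rac-5-bromo-2-methylhexa-1,5-dien-3-ol
Product: 5 (R)-5-bromo-2-methylhexa-1,5-dien-3-ol
Conditions: Ti(OiPr)4 (0.15 equiv), L-(+)-DIPT (0.2 equiv), t-BuOOH (0.6 equiv), 4 Å MS, CH2Cl2, −20 °C
Reagents that add atoms: none
Why: Sharpless kinetic resolution (Katsuki–Sharpless epoxidation) with the L-(+)-tartrate catalyst should epoxidise the isopropenyl group of the (S)-alcohol quickly and leave the mismatched (R)-alcohol, which is recovered; this sets the only stereocentre of the target, at the cost of at most half of 4, and the electron-poor homoallylic vinyl bromide is not epoxidised.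

Step 3
Reactants: 5 (R)-5-bromo-2-methylhexa-1,5-dien-3-ol
Product: 6 (R)-[(5-bromo-2-methylhexa-1,5-dien-3-yl)oxy](tert-butyl)dimethylsilane
Conditions: TBSCl, imidazole, DMF, 0 °C to rt
Reagents that add atoms: tert-butyldimethylsilyl chloride, CC(C)(C)[Si](C)(C)Cl
Why: Standard imidazole-promoted O-silylation of a secondary alcohol, which does not touch the stereocentre and masks the hydroxyl for the organolithium step.

Step 4
Reactants: 6 (R)-[(5-bromo-2-methylhexa-1,5-dien-3-yl)oxy](tert-butyl)dimethylsilane; 7 N-methoxy-N-methylacetamide
Product: 9 (R)-5-(tert-butyldimethylsilyloxy)-6-methyl-3-methylidenehept-6-en-2-one, via vinyllithium 8 (not isolated)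
Conditions: t-BuLi (2.1 equiv), Et2O, −78 °C; then 7, −78 to −30 °C; poured into cold 1 M HCl
Reagents that add atoms: none
Why: Bromine–lithium exchange followed by Weinreb ketone synthesis should place the acetyl group on the carbon that already carries the methylidene, so no regiochemical question arises; the chelated tetrahedral adduct prevents over-addition and the cold acidic quench protonates the released amine before it can add to the enone.

Step 5
Reactants: 9 (R)-5-(tert-butyldimethylsilyloxy)-6-methyl-3-methylidenehept-6-en-2-one
Product: 10 (R)-2,5-bis(tert-butyldimethylsilyloxy)-6-methyl-3-methylidenehepta-1,6-diene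
Conditions: TBSOTf, Et3N, CH2Cl2, −78 to 0 °C
Reagents that add atoms: tert-butyldimethylsilyl triflate, CC(C)(C)[Si](C)(C)OS(=O)(=O)C(F)(F)F
Why: Soft enolisation and O-silylation of a methyl ketone whose only α-hydrogens are on the methyl group should give the 2-siloxy-1,3-diene as a single regioisomer (silyl enol ether formation).

**Alkyne fragment**

Step 6
Reactants: 11 phloroacetophenone (2',4',6'-trihydroxyacetophenone); 12 diethyl oxalate
Product: 14 ethyl 5,7-dihydroxy-4-oxo-4H-chromene-2-carboxylate, via diketo ester 13 (not isolated)
Conditions: NaOEt (5 equiv), EtOH, reflux; then conc. HCl, EtOH, reflux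
Reagents that add atoms: none
Why: Crossed Claisen condensation of the methyl ketone with the non-enolisable oxalate, then acid-catalysed cyclodehydration of an ortho hydroxyl onto the 2-keto group, is the established chromone-2-carboxylate synthesis; the symmetry of ring A makes both ortho hydroxyls equivalent.

Step 7
Reactants: 14 ethyl 5,7-dihydroxy-4-oxo-4H-chromene-2-carboxylate
Product: 15 5,7-dihydroxy-2-(hydroxymethyl)-4H-chromen-4-one
Conditions: NaBH4 (excess), MeOH/THF, 0 °C; then dilute acid to pH 5
Reagents that add atoms: none
Why: Chemoselective borohydride reduction of the activated ester on C2 should succeed because the C4 carbonyl is a hydrogen-bonded vinylogous ester that the 7-phenoxide formed in the flask deactivates further.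

Step 8
Reactants: 15 5,7-dihydroxy-2-(hydroxymethyl)-4H-chromen-4-one
Product: 16 5,7-dihydroxy-4-oxo-4H-chromene-2-carbaldehyde
Conditions: activated MnO2 (10 equiv), acetone, rt
Reagents that add atoms: none
Why: Heterogeneous MnO2 oxidation is selective for the allylic-type primary alcohol on C2, stops at the aldehyde and leaves the phenols of the electron-poor ring A alone.

Step 9
Reactants: 16 5,7-dihydroxy-4-oxo-4H-chromene-2-carbaldehyde
Product: 17 2-ethynyl-5,7-dihydroxy-4H-chromen-4-one
Conditions: dimethyl (1-diazo-2-oxopropyl)phosphonate, K2CO3 (3.5 equiv), MeOH, 0 °C to rt; then pH 5 buffer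
Reagents that add atoms: dimethyl (1-diazo-2-oxopropyl)phosphonate (Bestmann–Ohira reagent), CC(=O)C(=[N+]=[N-])P(=O)(OC)OC
Why: Seyferth–Gilbert homologation in its Ohira–Bestmann form (olefination to a diazoalkene, loss of N2, 1,2-hydrogen shift of the alkylidene carbene) should give the terminal alkyne, while the 7-phenoxide present in the basic medium makes the pyrone ring and the new enyne poor acceptors for methoxide.

Step 10
Reactants: 17 2-ethynyl-5,7-dihydroxy-4H-chromen-4-one
Product: 18 2-ethynyl-5-hydroxy-7-(triisopropylsilyloxy)-4H-chromen-4-one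
Conditions: TIPSCl (1.1 equiv), Et3N, THF, 0 °C to rt
Reagents that add atoms: triisopropylsilyl chloride, CC(C)[Si](Cl)(C(C)C)C(C)C
Why: Selective O-silylation of the acidic, unchelated 7-hydroxyl removes the only proton that could destroy the silyl enol ether in step 11, while the 5-hydroxyl stays locked in its hydrogen bond to the C4 carbonyl.

**Union and end game**

Step 11
Reactants: 10 (R)-2,5-bis(tert-butyldimethylsilyloxy)-6-methyl-3-methylidenehepta-1,6-diene; 18 2-ethynyl-5-hydroxy-7-(triisopropylsilyloxy)-4H-chromen-4-one
Product: 19 2-{4-(tert-butyldimethylsilyloxy)-5-[(R)-2-(tert-butyldimethylsilyloxy)-3-methylbut-3-en-1-yl]cyclohexa-1,4-dien-1-yl}-5-hydroxy-7-(triisopropylsilyloxy)-4H-chromen-4-one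
Conditions: 10 (1.5 equiv), BHT (cat.), toluene (1 M), 120 °C, sealed tube
Reagents that add atoms: none
Why: Diene and alkyne should combine in a single-step Diels–Alder reaction of normal electron demand with an unsymmetrical transition state, the HOMO of the siloxydiene meeting an alkyne LUMO that is lowered by conjugation through C2=C3 to the C4 carbonyl and further by the internal hydrogen bond from the 5-hydroxyl to that carbonyl. The closest known reaction type is the cycloaddition of 2-siloxy-1,3-dienes to acceptor-substituted alkynes, which gives 1-siloxycyclohexa-1,4-dienes that are later dehydrogenated to aryl silyl ethers. Ring B closes as a six-membered carbocycle by an intermolecular suprafacial (4+2) union that forms C5'–C6' and C1'–C2' together. No stereocentre is created, since the new ring positions are sp2 carbons or CH2 groups, and the silyl-protected (R)-carbinol centre is a spectator under neutral thermal conditions. Regiochemistry must place the silyloxy carbon across the ring from the chromone-bearing carbon; this should follow because the enol ether oxygen makes its own CH2 terminus the most nucleophilic diene carbon, the terminal alkyne carbon is the most electrophilic dienophile carbon, and the alkyl branch on the neighbouring diene carbon polarises the diene only weakly the other way. Chemoselectivity is expected because the chromone C2=C3 bond is donor-substituted and hindered and the two 1,1-disubstituted alkenes of the side chain are unactivated.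

Step 12
Reactants: 19 (the cyclohexa-1,4-diene adduct)
Product: 20 2-{4-(tert-butyldimethylsilyloxy)-3-[(R)-2-(tert-butyldimethylsilyloxy)-3-methylbut-3-en-1-yl]phenyl}-5-hydroxy-7-(triisopropylsilyloxy)-4H-chromen-4-one
Conditions: DDQ (1.1 equiv), toluene, 0 °C to rt
Reagents that add atoms: none
Why: DDQ dehydrogenation (hydride abstraction from the doubly allylic C2' methylene to a siloxy-stabilised cyclohexadienyl cation, then proton loss from C5') should aromatise ring B with the silyl ether retained, the gain in aromaticity making this far faster than attack on the allylic silyl ether.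

Step 13
Reactants: 20 (the tris-silyl flavone)
Product: 21 5,7-dihydroxy-2-{4-hydroxy-3-[(R)-2-hydroxy-3-methylbut-3-en-1-yl]phenyl}-4H-chromen-4-one (CNP0184617.1)
Conditions: Bu4NF (4 equiv), THF, 0 °C to rt; then AcOH
Reagents that add atoms: none
Why: Fluoride-induced Si–O cleavage removes the two aryl silyl ethers and the secondary allylic silyl ether in one operation, with only a brief weak-acid quench, so the stereocentre and the acid-sensitive side chain next to the 4'-phenol should survive.

**Compound list**

1 | methacrolein (2-methylprop-2-enal) | C=C(C)C=O | starting material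
2 | 2,3-dibromopropene | C=C(Br)CBr | starting material
3 | bis(2-bromoprop-2-en-1-yl)tin dibromide | C=C(Br)C[Sn](Br)(Br)CC(Br)=C | intermediate
4 | rac-5-bromo-2-methylhexa-1,5-dien-3-ol | C=C(C)C(O)CC(Br)=C | intermediate
5 | (R)-5-bromo-2-methylhexa-1,5-dien-3-ol | C=C(C)[C@H](O)CC(Br)=C | intermediate
6 | (R)-[(5-bromo-2-methylhexa-1,5-dien-3-yl)oxy](tert-butyl)dimethylsilane | C=C(C)[C@H](O[Si](C)(C)C(C)(C)C)CC(Br)=C | intermediate
7 | N-methoxy-N-methylacetamide | CC(=O)N(C)OC | starting material
8 | (R)-[4-(tert-butyldimethylsilyloxy)-5-methylhexa-1,5-dien-2-yl]lithium | C=C(C)[C@H](O[Si](C)(C)C(C)(C)C)CC([Li])=C | intermediate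
9 | (R)-5-(tert-butyldimethylsilyloxy)-6-methyl-3-methylidenehept-6-en-2-one | C=C(C)[C@H](O[Si](C)(C)C(C)(C)C)CC(=C)C(C)=O | intermediate
10 | (R)-2,5-bis(tert-butyldimethylsilyloxy)-6-methyl-3-methylidenehepta-1,6-diene | C=C(C)[C@H](O[Si](C)(C)C(C)(C)C)CC(=C)C(=C)O[Si](C)(C)C(C)(C)C | intermediate
11 | phloroacetophenone (2',4',6'-trihydroxyacetophenone) | CC(=O)c1c(O)cc(O)cc1O | starting material
12 | diethyl oxalate | CCOC(=O)C(=O)OCC | starting material
13 | ethyl 2,4-dioxo-4-(2,4,6-trihydroxyphenyl)butanoate | CCOC(=O)C(=O)CC(=O)c1c(O)cc(O)cc1O | intermediate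
14 | ethyl 5,7-dihydroxy-4-oxo-4H-chromene-2-carboxylate | CCOC(=O)c1cc(=O)c2c(O)cc(O)cc2o1 | intermediate
15 | 5,7-dihydroxy-2-(hydroxymethyl)-4H-chromen-4-one | OCc1cc(=O)c2c(O)cc(O)cc2o1 | intermediate
16 | 5,7-dihydroxy-4-oxo-4H-chromene-2-carbaldehyde | O=Cc1cc(=O)c2c(O)cc(O)cc2o1 | intermediate
17 | 2-ethynyl-5,7-dihydroxy-4H-chromen-4-one | C#Cc1cc(=O)c2c(O)cc(O)cc2o1 | intermediate
18 | 2-ethynyl-5-hydroxy-7-(triisopropylsilyloxy)-4H-chromen-4-one | C#Cc1cc(=O)c2c(O)cc(O[Si](C(C)C)(C(C)C)C(C)C)cc2o1 | intermediate
19 | 2-{4-(tert-butyldimethylsilyloxy)-5-[(R)-2-(tert-butyldimethylsilyloxy)-3-methylbut-3-en-1-yl]cyclohexa-1,4-dien-1-yl}-5-hydroxy-7-(triisopropylsilyloxy)-4H-chromen-4-one | C=C(C)[C@H](O[Si](C)(C)C(C)(C)C)CC1=C(O[Si](C)(C)C(C)(C)C)CC=C(c2cc(=O)c3c(O)cc(O[Si](C(C)C)(C(C)C)C(C)C)cc3o2)C1 | intermediate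
20 | 2-{4-(tert-butyldimethylsilyloxy)-3-[(R)-2-(tert-butyldimethylsilyloxy)-3-methylbut-3-en-1-yl]phenyl}-5-hydroxy-7-(triisopropylsilyloxy)-4H-chromen-4-one | C=C(C)[C@H](O[Si](C)(C)C(C)(C)C)Cc1cc(-c2cc(=O)c3c(O)cc(O[Si](C(C)C)(C(C)C)C(C)C)cc3o2)ccc1O[Si](C)(C)C(C)(C)C | intermediate
21 | 5,7-dihydroxy-2-{4-hydroxy-3-[(R)-2-hydroxy-3-methylbut-3-en-1-yl]phenyl}-4H-chromen-4-one | C=C(C)[C@H](O)Cc1cc(-c2cc(=O)c3c(O)cc(O)cc3o2)ccc1O | target

**Count.** Total: 13 steps. Longest linear sequence: 8 steps (steps 1–5 or steps 6–10, then steps 11–13).

**Steps most likely to fail**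

Step 11. The alkyne is activated only through the vinylogous carbonyl, so the cycloaddition may be slow. The diene may then be lost to protodesilylation or dimerisation, or add with incomplete regiocontrol. Fallback: 10 and 18 would be joined by a cobalt-catalysed formal (4+2) cycloaddition (CoBr2(dppe), Zn dust, ZnI2, CH2Cl2, rt). Zinc reduces the divalent cobalt salt to a monovalent cobalt species, which couples diene and alkyne oxidatively to a metallacycle and releases the same cyclohexa-1,4-diene 19 by reductive elimination. This is known for 2-siloxybutadienes with terminal alkynes and does not depend on the electron demand of the alkyne. The regiochemistry would then rest on the ligand and would have to be confirmed. No new compound arises (F0); the route is rejoined at 19.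

Step 9. Methoxide may attack the pyrone ring or add to the newly formed enyne, and the sparingly soluble phenoxide may react sluggishly. Fallback: setting out from 16, the 7-hydroxyl would be silylated first (TIPSCl, Et3N, THF) to give 5-hydroxy-4-oxo-7-(triisopropylsilyloxy)-4H-chromene-2-carbaldehyde F1. Wittig bromomethylenation (Ph3PCH2Br bromide, KOtBu, THF, −78 °C) would give (Z)-2-(2-bromoethenyl)-5-hydroxy-7-(triisopropylsilyloxy)-4H-chromen-4-one F2. Dehydrobromination with further KOtBu (−78 to 0 °C), an aprotic olefination–elimination sequence with a hindered base, would return to the route at 18.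

Step 4. The amine released on quench may add to the α-methylene ketone, and the enone may oligomerise or suffer a second organolithium addition. Fallback: setting out from 6, a Stille coupling with tributyl(1-ethoxyvinyl)stannane (Pd(PPh3)4, a zerovalent palladium catalyst, toluene, 100 °C) would give (R)-tert-butyl[(6-ethoxy-2-methyl-5-methylidenehepta-1,6-dien-3-yl)oxy]dimethylsilane F3. Brief hydrolysis of its enol ether (0.5 M HCl, THF, 0 °C) would return to the route at 9 without any organolithium or free amine.

**Further compounds**

F0 | step 11 | none | none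
F1 | step 9 | 5-hydroxy-4-oxo-7-(triisopropylsilyloxy)-4H-chromene-2-carbaldehyde | O=Cc1cc(=O)c2c(O)cc(O[Si](C(C)C)(C(C)C)C(C)C)cc2o1
F2 | step 9 | (Z)-2-(2-bromoethenyl)-5-hydroxy-7-(triisopropylsilyloxy)-4H-chromen-4-one | Br/C=C\c1cc(=O)c2c(O)cc(O[Si](C(C)C)(C(C)C)C(C)C)cc2o1
F3 | step 4 | (R)-tert-butyl[(6-ethoxy-2-methyl-5-methylidenehepta-1,6-dien-3-yl)oxy]dimethylsilane | C=C(C)[C@H](O[Si](C)(C)C(C)(C)C)CC(=C)C(=C)OCC
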